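Assumption: phenols 1 and 4 are bought with their oxygen pattern already in place, and 8 is taken from a cylinder and used at about 1 atm.

## Structural features

Compound 12 is a flavone: a benzene ring A fused through the C4a–C8a bond to a 4-pyranone ring C, which carries a second benzene ring B on C2 through the C2–C1' bond. The molecule is flat and achiral and has no stereocentre, so no relative or absolute configuration has to be set. Besides the carbonyl oxygen, seven oxygens sit on the frame: the ring oxygen O1 on C8a, OMe on C3 (an enol ether inside a vinylogous ester), OH on C6 and OMe on C7 of ring A, and OMe on C2' and C4' with OH on C5' of ring B. Seen from the three-carbon bridge C4–C3–C2, ring A and ring B have the same 2,4,5-trioxygenation, and in each ring the free hydroxyl stands para to the oxygen that is ortho to the bridge (O1 or the C2' methoxy). The fragile groups are the two para-alkoxyphenols, which are easily oxidised to quinones, and any methoxy group ortho to a carbonyl, which strong Lewis acids cleave; the C3 enol ether and the other aryl ethers are robust. The real difficulty is regiochemical: carbon must enter each ring at the one position para to a methoxy group, and the oxygens on C6 and C5' must be carried in a masked form that can be released at the end without touching four methyl ethers. The key step exploits that C4 is an isolated carbonyl carbon between the aromatic carbon C4a of ring A and C3, and that C3 is the acidic α-carbon of the ketone formed by C2 and ring B, so that C4 can be supplied as carbon monoxide between an aryl electrophile and an enolate.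

## Logic of the disconnections

12 ⇒ 11. The O–H bonds on C6 and C5' are traced back to O–CH2Ph bonds. The cut comes last because the free para-alkoxyphenols of 12 would not tolerate the halogenation, Lewis-acid, enolate and palladium steps, and because benzyl is the one ether that can be told apart from four methyl ethers. The gain is that every earlier intermediate is phenol-free and that both hydroxyls appear in one operation. The demand is a hydrogenolysis that leaves the C2–C3 double bond and the C4 carbonyl of 11 alone.

11 ⇒ 9 (through 10). The O1–C2 bond is cut and water is added back across C2–C3, which opens ring C to a 1,3-diketone; O1 is capped as a methoxymethyl acetal. The cut is made here because condensation of an ortho-hydroxyaryl 1,3-diketone is the most dependable way to close a 4-pyranone, and because only ring A has an unmasked ortho oxygen once the acetal is gone, so the direction of closure is fixed. The gain is an open chain with no ring C. The demand is one acid treatment that removes the acetal, giving 10, and dehydrates without cleaving benzyl ethers or splitting the diketone.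

9 ⇒ 3 + 7 + 8. The C4a–C4 and C4–C3 bonds are cut and C4 is recognised as 8. The cut is placed at the only carbon of the bridge that is flanked by an sp2 carbon able to carry iodine and by an enolisable carbon. The gain is the largest available: two arenes of similar size and the same oxygenation logic, joined convergently with two C–C bonds formed in one step. The demand is that CO insertion outruns direct arylation, that acylation occurs at carbon and not at oxygen, that the product does not react again, and that the acetal and benzyl ethers tolerate the conditions.

3 ⇒ 2. The O–CH2OCH3 bond on the C8a oxygen is cut. The mask is needed because a free ortho phenoxide would intercept the aroylpalladium intermediate; the acetal is chosen because the acid that closes ring C also removes it. The demand is a clean O-alkylation of a hindered, acidic ortho-iodophenol.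

2 ⇒ 1. The C4a–I bond is cut. In 1 the free hydroxyl (ortho) and the C7 methoxy (para) both direct an electrophile to C4a, and the C6 oxygen is already benzylated, so the two ring A oxygens that must end up different are different from the start. The demand is a single iodination at that position without oxidation of the electron-rich phenol.

7 ⇒ 5 + 6. The C1'–C2 bond is cut. The position para to the C2' methoxy and ortho to the C4' methoxy is the most nucleophilic carbon of 5, and 6 delivers C2, C3 and the C3 methoxy group in one piece. The demand is a Lewis acid mild enough to spare the benzyl ether and the methoxy group ortho to the new carbonyl, and to avoid loss of CO from the α-alkoxy acyl unit.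

5 ⇒ 4. The O–CH2Ph bond on the C5' oxygen is cut. This gives a purchasable phenol with the full ring B oxygen pattern; the only demand is a routine O-benzylation.

## Other disconnections considered

Alternative 1: The cut is the C8a–C4a bond, so ring A is built and not bought. In the forward sense, a cyclobutenone A2 with OH and an alkenyl chain on its sp3 carbon would be heated. Four-electron ring opening to a dienylketene, six-electron closure between the ketene carbon (future C8a) and the far alkene carbon (future C4a), and tautomerisation would give the hydroquinone A1. In A1, C4a already carries C4 and C3 as a ketal-masked methoxymethyl ketone.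
- In its favour: every ring A substituent is placed by construction and not by directing effects. On this structural point the alternative is the better plan, since the chosen route relies on the regioselectivity of an iodination. The key step needs no metal, no toxic gas and no reagent, and the sense of ring opening (hydroxyl outward, alkenyl inward) is dependable.
- Against it here: the ring A pattern it builds is that of a purchasable phenol (1), so the effort answers a question the target does not ask. A1 is an air-sensitive hydroquinone whose two hydroxyls (on C6 and C8a) must then be distinguished. Ring B would still have to be attached by O-aroylation, Baker–Venkataraman acyl shift and cyclodehydration.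
- Comparison: in mechanism the pericyclic cascade is as well understood as the palladium cycle (equal). In step economy it is clearly behind: A2 should need four or five steps and A1 is about five more from 12, against seven steps in all for the chosen plan.

Alternative 2: The cuts are the two aryl–carbonyl bonds C4a–C4 and C1'–C2, made together on the recognition that ring A (with O1 written as a methyl ether) and ring B are the same arene. In the forward sense, two molecules of the pivalate A4 would be acylated para to the C2 methoxy group by the diacid chloride A5 under SnCl4 to give the symmetric diketone A3.
- In its favour: one arene and one three-carbon unit, no palladium and no CO. Up to the diketone stage its step economy is better than that of the chosen plan (about three steps including the preparation of A5, against five to reach 9).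
- Against it here: the symmetry must be broken afterwards by cleaving exactly one of two equivalent methoxy groups ortho to a carbonyl to create O1. A Lewis acid acting through a chelate sees two identical sites, plus a third ether on the central carbon, so over-demethylation is a real threat. The chosen plan distinguishes O1 from the C2' oxygen from its first step (acetal against methyl).
- Further points against: A5 is not a catalogue reagent. As a malonyl chloride with an α-hydrogen and an α-alkoxy group it can lose HCl to a ketene or lose CO on ionisation, and the monoacylated β-keto acid chloride shares these weaknesses. The pivaloyloxy groups also lower the nucleophilicity of A4.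
- Comparison: on structure the alternative uses the hidden symmetry more fully. On mechanism both plans acylate an electron-rich arene, and the regiochemistry of the alternative is equal to that of step 4. If the mono-demethylation could be made selective, the alternative would be the shorter synthesis (about five steps against seven). Its risk is concentrated in a double acylation and a desymmetrisation that lack close analogy, which is why it is not chosen.

Alternative 3: The cut is the O1–C8a bond, so ring A enters with hydrogen on C8a and oxygen only on C6 and C7. In the forward sense, the phenol of the open-chain diketone A7 would be oxidised at a graphite anode in 1,1,1,3,3,3-hexafluoropropan-2-ol with Bu4NBF4. The electron-poor ring would be attacked para to the hydroxyl (at C8a) by the enol oxygen attached to C2, and loss of a proton would give the flavone A6, with C6–OH free and the C5' oxygen still benzylated.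
- In its favour: O1 is introduced by C–H functionalisation, so ring A needs neither iodination nor a masked ortho oxygen. No palladium, no CO and no stoichiometric oxidant are used. The C6 hydroxyl, a liability elsewhere, becomes the directing element; in this economy of design the alternative is the better plan.
- Step economy should be about equal: Claisen-type assembly of A7 from two protected building blocks, electrolysis, one hydrogenolysis.
- Against it here: A6 is a hydroquinone monoether (O1 para to OH) and should be easier to oxidise than A7, so over-oxidation towards a quinone is inherent. Closure at C5, which is also ortho to the acyl group and ortho to the hydroxyl, would compete with closure at C8a. Ring B, a trialkoxybenzene, should have an oxidation potential close to that of the phenol.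
- Comparison: on mechanism, anodic C–O coupling of a diketone enol oxygen to a phenol ring has no close precedent, so the decisive step would be a new method, whereas the chosen key step belongs to a known reaction type. On structure both plans pass through the same kind of 2-methoxy-1,3-diketone. The chosen plan closes ring C by a redox-neutral condensation; the alternative closes it by oxidation in the presence of three oxidisable arenes.

Key step: step 5

Step 1
Reactants: 1 4-(benzyloxy)-3-methoxyphenol
Product: 2 4-(benzyloxy)-2-iodo-5-methoxyphenol
Conditions: NIS (1.0 equiv), MeCN, −10 °C → rt, dark
Reagents that add atoms: N-iodosuccinimide, O=C1CCC(=O)N1I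
Why: Electrophilic aromatic iodination; the free OH (ortho) and the C3 methoxy (para) both direct to C6 of 1, whereas C2 is flanked by two substituents and C5 is activated only by the benzyloxy group. One equivalent of a mild iodine source at low temperature limits di-iodination and oxidation of the hydroquinone monoether.

Step 2
Reactants: 2 4-(benzyloxy)-2-iodo-5-methoxyphenol
Product: 3 1-(benzyloxy)-5-iodo-2-methoxy-4-(methoxymethoxy)benzene
Conditions: MOMCl, i-Pr2NEt, CH2Cl2, 0 °C → rt
Reagents that add atoms: chloromethyl methyl ether, COCCl
Why: Williamson-type O-alkylation of the phenol with a reactive α-chloro ether. The acetal masks the oxygen that becomes O1 so that it cannot trap the aroylpalladium intermediate in step 5, and it is removed by the acid that closes ring C.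

Step 3
Reactants: 4 2,4-dimethoxyphenol
Product: 5 1-(benzyloxy)-2,4-dimethoxybenzene
Conditions: BnBr, K2CO3, acetone, reflux
Reagents that add atoms: benzyl bromide, BrCc1ccccc1
Why: Williamson ether synthesis on the phenoxide. The benzyl ether is distinguishable from the methyl ethers and is removed together with the ring A benzyl group in step 7.

Step 4
Reactants: 5 1-(benzyloxy)-2,4-dimethoxybenzene; 6 methoxyacetyl chloride
Product: 7 1-[5-(benzyloxy)-2,4-dimethoxyphenyl]-2-methoxyethan-1-one
Conditions: SnCl4 (1.1 equiv), CH2Cl2, −40 → 0 °C
Reagents that add atoms: none
Why: Friedel–Crafts acylation; C5 of 5 is para to the C2 methoxy and ortho to the C4 methoxy, C3 is hindered between two methoxy groups, C6 is activated only by the benzyloxy group, and the ketone formed deactivates the ring against a second acylation. SnCl4 at low temperature is preferred to AlCl3 so that the benzyl ether, the methoxy group ortho to the new carbonyl and the α-alkoxy acyl unit (prone to loss of CO) stay intact.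

Step 5
Reactants: 3 1-(benzyloxy)-5-iodo-2-methoxy-4-(methoxymethoxy)benzene; 7 1-[5-(benzyloxy)-2,4-dimethoxyphenyl]-2-methoxyethan-1-one; 8 carbon monoxide
Product: 9 1-[5-(benzyloxy)-4-methoxy-2-(methoxymethoxy)phenyl]-3-[5-(benzyloxy)-2,4-dimethoxyphenyl]-2-methoxypropane-1,3-dione (racemic, enolisable)
Conditions: 8 (1 atm), Pd(dba)2 (5 mol %), 4,5-bis(diphenylphosphino)-9,9-dimethylxanthene (6 mol %), MgCl2 (2 equiv), Et3N (3 equiv), 1,4-dioxane, 80 °C; then cold aq. citric acid
Reagents that add atoms: none
Why: Pd(dba)2 and the wide-bite-angle diphosphine give a zerovalent palladium complex that adds oxidatively to the C4a–I bond of 3; the arylpalladium iodide formed (divalent palladium) binds 8, and migratory insertion gives the aroylpalladium species, which forms C4a–C4. MgCl2 and Et3N enolise 7 reversibly, with magnesium held between the carbonyl oxygen and the α-methoxy oxygen, and this chelated enolate is acylated at carbon by the aroylpalladium (enolate transfer to palladium, then acyl–carbon reductive elimination), which forms C4–C3 and returns zerovalent palladium. The closest known reaction type is the palladium-catalysed carbonylative α-arylation of ketones with aryl iodides to 1,3-diketones, run here with the magnesium halide and amine enolisation used for carbon acids in such couplings. No ring is closed. The new stereocentre between the two carbonyls of 9 is formed racemic, is enolisable and becomes sp2 in step 6, so nothing controls it and nothing needs to. The step needs carbonylative coupling to beat direct arylation, which the CO atmosphere, the fast CO insertion into an electron-rich aryl–palladium bond and the diphosphine secure, and it needs C-acylation to beat O-acylation, which the tight magnesium chelate secures. A second acylation is excluded because 9 is more acidic than 7 and rests as its magnesium diketonate until the mild acidic work-up. The acetal on the ortho oxygen of 3 prevents that oxygen from trapping the aroylpalladium intermediate as a phenoxide.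

Step 6
Reactants: 9 1-[5-(benzyloxy)-4-methoxy-2-(methoxymethoxy)phenyl]-3-[5-(benzyloxy)-2,4-dimethoxyphenyl]-2-methoxypropane-1,3-dione
Product: 11 6-(benzyloxy)-2-[5-(benzyloxy)-2,4-dimethoxyphenyl]-3,7-dimethoxy-4H-chromen-4-one, via ring A phenol diketone 10 (not isolated)
Conditions: conc. HCl, MeOH/THF, 60 °C
Reagents that add atoms: none
Why: Acid-catalysed acetal cleavage frees the C8a phenol (10); its oxygen adds to the ring B carbonyl (6-exo-trig) to give the cyclic hemiketal, and loss of water gives the 4-pyranone, the classical cyclodehydration of ortho-hydroxyaryl 1,3-diketones. Only ring A has a free ortho oxygen (ring B carries OMe on C2'), so the closure has one possible direction, and aryl benzyl and methyl ethers are stable to HCl in methanol.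

Step 7
Reactants: 11 6-(benzyloxy)-2-[5-(benzyloxy)-2,4-dimethoxyphenyl]-3,7-dimethoxy-4H-chromen-4-one
Product: 12 6-hydroxy-2-(5-hydroxy-2,4-dimethoxyphenyl)-3,7-dimethoxy-4H-chromen-4-one (6,5'-dihydroxy-3,7,2',4'-tetramethoxyflavone)
Conditions: H2 (1 atm), 10% Pd/C, THF/MeOH, rt
Reagents that add atoms: none
Why: Catalytic hydrogenolysis of the two aryl benzyl ethers. The tetrasubstituted C2–C3 double bond of the vinylogous ester, the C4 carbonyl and the aryl methyl ethers should be inert to H2 over Pd/C at ambient pressure and temperature.

Compound list
1 | 4-(benzyloxy)-3-methoxyphenol | COc1cc(O)ccc1OCc1ccccc1 | starting material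
2 | 4-(benzyloxy)-2-iodo-5-methoxyphenol | COc1cc(O)c(I)cc1OCc1ccccc1 | intermediate
3 | 1-(benzyloxy)-5-iodo-2-methoxy-4-(methoxymethoxy)benzene | COCOc1cc(OC)c(OCc2ccccc2)cc1I | intermediate
4 | 2,4-dimethoxyphenol | COc1ccc(O)c(OC)c1 | starting material
5 | 1-(benzyloxy)-2,4-dimethoxybenzene | COc1ccc(OCc2ccccc2)c(OC)c1 | intermediate
6 | methoxyacetyl chloride | COCC(Cl)=O | starting material
7 | 1-[5-(benzyloxy)-2,4-dimethoxyphenyl]-2-methoxyethan-1-one | COCC(=O)c1cc(OCc2ccccc2)c(OC)cc1OC | intermediate
8 | carbon monoxide | [C-]#[O+] | starting material
9 | 1-[5-(benzyloxy)-4-methoxy-2-(methoxymethoxy)phenyl]-3-[5-(benzyloxy)-2,4-dimethoxyphenyl]-2-methoxypropane-1,3-dione (racemic, enolisable) | COCOc1cc(OC)c(OCc2ccccc2)cc1C(=O)C(OC)C(=O)c1cc(OCc2ccccc2)c(OC)cc1OC | intermediate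
10 | 1-[5-(benzyloxy)-2-hydroxy-4-methoxyphenyl]-3-[5-(benzyloxy)-2,4-dimethoxyphenyl]-2-methoxypropane-1,3-dione (racemic, enolisable, not isolated) | Oc1cc(OC)c(OCc2ccccc2)cc1C(=O)C(OC)C(=O)c1cc(OCc2ccccc2)c(OC)cc1OC | intermediate
11 | 6-(benzyloxy)-2-[5-(benzyloxy)-2,4-dimethoxyphenyl]-3,7-dimethoxy-4H-chromen-4-one | COc1cc(OC)c(-c2oc3cc(OC)c(OCc4ccccc4)cc3c(=O)c2OC)cc1OCc1ccccc1 | intermediate
12 | 6-hydroxy-2-(5-hydroxy-2,4-dimethoxyphenyl)-3,7-dimethoxy-4H-chromen-4-one | COc1cc(OC)c(-c2oc3cc(OC)c(O)cc3c(=O)c2OC)cc1O | target

Total step count: 7. Longest linear sequence: 5 steps (steps 1, 2, 5, 6, 7, or equally steps 3, 4, 5, 6, 7).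

Least certain steps

Step 5 (key step). The most likely failure is that enolisation of 7 by MgCl2 and Et3N falls behind the formation of the aroylpalladium intermediate. The catalyst would then drain into side channels (reduction of the aroyl unit, direct arylation of the enolate without CO, O-acylation) or rest as inactive palladium carbonyl species; the ortho acetal oxygen of 3 also slows oxidative addition. The fallback gives up catalysis for stepwise carboxylation and Claisen-type acylation, sets out from 3 and comes back at 9. Iodine–magnesium exchange on 3 (i-PrMgCl·LiCl, THF, −20 °C) and quenching with CO2, with work-up near pH 4 to keep the acetal, would give 5-(benzyloxy)-4-methoxy-2-(methoxymethoxy)benzoic acid F1. 1,1'-Carbonyldiimidazole in THF would turn it into [5-(benzyloxy)-4-methoxy-2-(methoxymethoxy)phenyl](1H-imidazol-1-yl)methanone F2. F2 would be added to the lithium enolate of 7 (LiN(SiMe3)2, 2 equiv, THF, −78 → 0 °C) to give 9 after mild acidic work-up. The same two bonds are made, C4a–C4 first and C4–C3 second.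

Step 4. The most likely failures are Lewis-acid induced loss of CO from the α-alkoxy acyl cation, which would lead to alkoxymethylation of the arene instead of acylation, and cleavage of the benzyl ether, whose oxygen sits next to a methoxy group and can chelate tin. The fallback replaces electrophilic acylation by an aryl-metal route, sets out from 5 and comes back at 7. NBS in MeCN at 0 °C would brominate the same, most activated position to give 1-(benzyloxy)-5-bromo-2,4-dimethoxybenzene F3. Bromine–lithium exchange (n-BuLi, THF, −78 °C) and addition of N,2-dimethoxy-N-methylacetamide would give 7 on aqueous work-up, with no Lewis acid and no acyl cation involved.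

Step 1. The most likely failures are iodination at the crowded position between OH and OMe or a second iodination, and oxidation of the free para-alkoxyphenol towards a quinone by the iodinating agent. The fallback reverses the order of masking and halogenation, sets out from 1 and comes back at 3, bypassing 2. MOMCl and i-Pr2NEt in CH2Cl2 would first give 1-(benzyloxy)-2-methoxy-4-(methoxymethoxy)benzene F4, which is no longer a phenol and is much less prone to oxidation. NIS in MeCN at rt would then iodinate the position para to the methoxy group and ortho to the acetal oxygen, the only doubly activated unhindered carbon, to give 3.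

Step 7. The most likely failures are stalling after loss of the first benzyl group, through precipitation of the partly deprotected flavone on the catalyst, and slow saturation of the C2–C3 double bond if the reaction is forced. The fallback moves the hydrogenolysis in front of the ring closure, sets out from 9 and comes back at 12, bypassing 11. H2 over 10% Pd/C in EtOAc would convert 9 into 1-[5-hydroxy-4-methoxy-2-(methoxymethoxy)phenyl]-3-(5-hydroxy-2,4-dimethoxyphenyl)-2-methoxypropane-1,3-dione F5, a soluble open-chain compound with no pyranone to over-reduce. HCl in MeOH at 60 °C would then remove the acetal and close ring C to give 12 directly; the two liberated phenols are meta to their acyl groups and cannot take part in the closure.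

## Further compounds

F1 | step 5 | 5-(benzyloxy)-4-methoxy-2-(methoxymethoxy)benzoic acid | COCOc1cc(OC)c(OCc2ccccc2)cc1C(=O)O
F2 | step 5 | [5-(benzyloxy)-4-methoxy-2-(methoxymethoxy)phenyl](1H-imidazol-1-yl)methanone | COCOc1cc(OC)c(OCc2ccccc2)cc1C(=O)n1ccnc1
F3 | step 4 | 1-(benzyloxy)-5-bromo-2,4-dimethoxybenzene | COc1cc(OC)c(OCc2ccccc2)cc1Br
F4 | step 1 | 1-(benzyloxy)-2-methoxy-4-(methoxymethoxy)benzene | COCOc1ccc(OCc2ccccc2)c(OC)c1
F5 | step 7 | 1-[5-hydroxy-4-methoxy-2-(methoxymethoxy)phenyl]-3-(5-hydroxy-2,4-dimethoxyphenyl)-2-methoxypropane-1,3-dione (racemic, enolisable) | COCOc1cc(OC)c(O)cc1C(=O)C(OC)C(=O)c1cc(O)c(OC)cc1OC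
A1 | alternative 1 | 2-(2,5-dihydroxy-4-methoxyphenyl)-2-(methoxymethyl)-1,3-dioxolane | COCC1(OCCO1)c1cc(O)c(OC)cc1O
A2 | alternative 1 | 4-hydroxy-3-methoxy-4-{(E)-2-[2-(methoxymethyl)-1,3-dioxolan-2-yl]ethenyl}cyclobut-2-en-1-one (racemic) | COCC1(OCCO1)/C=C/C1(O)C(OC)=CC1=O
A3 | alternative 2 | 1,3-bis[2,4-dimethoxy-5-(pivaloyloxy)phenyl]-2-methoxypropane-1,3-dione | COC(C(=O)c1cc(OC(=O)C(C)(C)C)c(OC)cc1OC)C(=O)c1cc(OC(=O)C(C)(C)C)c(OC)cc1OC
A4 | alternative 2 | 2,4-dimethoxyphenyl pivalate | COc1ccc(OC(=O)C(C)(C)C)c(OC)c1
A5 | alternative 2 | methoxymalonyl dichloride | COC(C(Cl)=O)C(Cl)=O
A6 | alternative 3 | 2-[5-(benzyloxy)-2,4-dimethoxyphenyl]-6-hydroxy-3,7-dimethoxy-4H-chromen-4-one | COc1cc(OC)c(-c2oc3cc(OC)c(O)cc3c(=O)c2OC)cc1OCc1ccccc1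
A7 | alternative 3 | 1-[5-(benzyloxy)-2,4-dimethoxyphenyl]-3-(3-hydroxy-4-methoxyphenyl)-2-methoxypropane-1,3-dione (racemic, enolisable) | COc1ccc(cc1O)C(=O)C(OC)C(=O)c1cc(OCc2ccccc2)c(OC)cc1OC
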